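Everything rests on cutting the C2–C3 bond of the oxepine. The aryl ketone, its CH2 and the CO2H on the quaternary ether carbon C2 are the opened form of a 5-aryl-furan-2(3H)-one ring, so C2 (furanone C3) becomes an acidic carbon that already bears ring oxygen O1 as an allyl ether. In one operation a chiral bifunctional base turns the racemic 3-alkoxy-5-aryl-furanone, whose ether arm carries the 1,1-disubstituted alkene, into a planar aromatic 2-oxidofuran and adds it through C3 to acrolein, which sets the fully substituted stereocentre. Methylenation, ring-closing metathesis at C5=C6 and opening of the lactone then deliver the acid.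

Key step: step 12

Assumption (chemistry): ethyl glyoxylate is used as the monomer, freshly distilled from its commercial toluene solution. The catalyst pseudo-enantiomer used in step 12 is the one that gives the (R) centre.

Abbreviations: Ar = 2,5-bis(methoxymethoxy)phenyl; R = (5E)-7-{[tert-butyl(dimethyl)silyl]oxy}-6-methyl-2-methylidenehept-5-en-1-yl, that is CH2C(=CH2)CH2CH2CH=C(CH3)CH2OTBS with the CH2OTBS group trans to the chain.

Step 1
Reactants: 1 2',5'-dihydroxyacetophenone
Product: 2 1-[2,5-bis(methoxymethoxy)phenyl]ethan-1-one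
Conditions: NaH, MOMCl, DMF, 0 °C to rt
Reagents that add atoms: chloromethyl methyl ether, COCCl
Why: Williamson-type O-alkylation in which NaH deprotonates both phenols, including the hydrogen-bonded ortho one, and the phenoxides displace chloride from MOMCl to give the bis-acetal, which should withstand every basic step that follows.

Step 2
Reactants: 2 1-[2,5-bis(methoxymethoxy)phenyl]ethan-1-one; 3 ethyl glyoxylate
Product: 5 ethyl 4-Ar-2-hydroxy-4-oxobutanoate (racemic), via lithium enolate 4 (not isolated)
Conditions: LiN(i-Pr)2, THF, −78 °C; then 3 (monomer), −78 °C; AcOH quench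
Reagents that add atoms: none
Why: Directed aldol addition in which the kinetic lithium enolate 4 of the methyl ketone should add at −78 °C to the aldehyde carbonyl of monomeric 3, far more electrophilic than its ester group, and the carbinol centre formed is racemic and is removed in step 3.

Step 3
Reactants: 5 ethyl 4-Ar-2-hydroxy-4-oxobutanoate
Product: 7 ethyl (2E)-4-Ar-4-oxobut-2-enoate, via mesylate 6 (not isolated)
Conditions: MsCl, Et3N, CH2Cl2, 0 °C to rt
Reagents that add atoms: none
Why: Mesylation followed by E1cB elimination (aldol dehydration), in which the acidic hydrogens next to the ketone let Et3N expel the mesylate of 6 and the conjugated enone ester should form with the thermodynamically preferred E geometry.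

Step 4
Reactants: 8 2-methylprop-2-en-1-ol; 9 prenyl bromide (1-bromo-3-methylbut-2-ene)
Product: 11 6-methyl-2-methylidenehept-5-en-1-ol, via dilithio dianion 10 (not isolated)
Conditions: n-BuLi (2.2 equiv), TMEDA, Et2O/hexane, 0 °C to rt; then 9, THF, −78 °C to rt; H2O
Reagents that add atoms: none
Why: Alkylation of the allylic dianion of methallyl alcohol, in which n-BuLi and TMEDA remove the O–H and then an allylic methyl hydrogen and the carbon terminus of 10 should displace bromide from the primary allylic halide by SN2 substitution.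

Step 5
Reactants: 11 6-methyl-2-methylidenehept-5-en-1-ol
Product: 12 6-methyl-2-methylidenehept-5-en-1-yl acetate
Conditions: Ac2O, pyridine, DMAP (cat.), CH2Cl2, 0 °C to rt
Reagents that add atoms: acetic anhydride, CC(=O)OC(C)=O
Why: Standard O-acylation of a primary alcohol under DMAP catalysis, which also lowers the electron density of the neighbouring 1,1-disubstituted alkene ahead of the oxidation.

Step 6
Reactants: 12 6-methyl-2-methylidenehept-5-en-1-yl acetate
Product: 13 (5E)-7-hydroxy-6-methyl-2-methylidenehept-5-en-1-yl acetate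
Conditions: SeO2 (cat.), t-BuOOH, salicylic acid (cat.), CH2Cl2, rt
Reagents that add atoms: selenium dioxide (catalytic oxygen carrier), O=[Se]=O; tert-butyl hydroperoxide (terminal oxygen source), CC(C)(C)OO
Why: Catalytic SeO2 allylic oxidation (ene reaction followed by a [2,3]-sigmatropic shift), in which the electron-rich trisubstituted alkene should react in preference to the acetate-deactivated one and the oxygen is delivered to the methyl group trans to the chain, which fixes the E geometry of the side-chain alkene.

Step 7
Reactants: 13 (5E)-7-hydroxy-6-methyl-2-methylidenehept-5-en-1-yl acetate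
Product: 14 (5E)-7-{[tert-butyl(dimethyl)silyl]oxy}-6-methyl-2-methylidenehept-5-en-1-yl acetate (R–OAc)
Conditions: TBSCl, imidazole, DMF, rt
Reagents that add atoms: tert-butyldimethylsilyl chloride, CC(C)(C)[Si](C)(C)Cl
Why: Silylation of a primary alcohol with TBSCl and imidazole, conditions under which the acetate stays in place.

Step 8
Reactants: 14 R–OAc
Product: 15 (5E)-7-{[tert-butyl(dimethyl)silyl]oxy}-6-methyl-2-methylidenehept-5-en-1-ol (R–OH)
Conditions: K2CO3 (cat.), MeOH, 0 °C to rt
Reagents that add atoms: none
Why: Base-catalysed transesterification (methanolysis of the acetate), to which the silyl ether and both alkenes are inert.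

Step 9
Reactants: 7 ethyl (2E)-4-Ar-4-oxobut-2-enoate; 15 R–OH
Product: 16 ethyl 4-Ar-4-oxo-2-(RO)butanoate (racemic)
Conditions: KN(SiMe3)2 (10 mol%), THF, −40 °C, slow addition of 7; AcOH quench
Reagents that add atoms: none
Why: Oxa-Michael addition in which the catalytic potassium alkoxide of 15 should add to the alkene carbon β to the ketone and α to the ester, the site activated by the stronger acceptor, while low temperature and slow addition of 7 hold back the reverse reaction, ester exchange and enolate oligomerisation; the new C–H centre is racemic, which is of no consequence because it is erased in step 12.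

Step 10
Reactants: 16 ethyl 4-Ar-4-oxo-2-(RO)butanoate
Product: 17 4-Ar-4-oxo-2-(RO)butanoic acid (racemic)
Conditions: Me3SnOH, ClCH2CH2Cl, 70 °C; cold 0.1 M aq. HCl wash
Reagents that add atoms: trimethyltin hydroxide, C[Sn](C)(C)O
Why: Ester hydrolysis with Me3SnOH under nearly neutral conditions, chosen over aqueous hydroxide because the β-alkoxy ketone could lose the alkoxide by E1cB elimination; the activated α-alkoxy ester should be cleaved while the silyl ether and the MOM acetals survive.

Step 11
Reactants: 17 4-Ar-4-oxo-2-(RO)butanoic acid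
Product: 18 5-Ar-3-(RO)furan-2(3H)-one (racemic)
Conditions: EDC·HCl, CH2Cl2, 0 °C to rt
Reagents that add atoms: none
Why: Carbodiimide-driven cyclodehydration of a γ-keto acid, in which the ketone oxygen should close onto the activated carboxyl group and loss of a C4 hydrogen gives the enol lactone, the classical conversion of 3-aroylpropanoic acids into 5-aryl-furan-2(3H)-ones carried out here without heat or added base.

Step 12
Reactants: 18 5-Ar-3-(RO)furan-2(3H)-one; 19 acrolein
Product: 21 3-[(3R)-5-Ar-2-oxo-3-(RO)-2,3-dihydrofuran-3-yl]propanal, via furanolate ion pair 20 (not isolated)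
Conditions: 9-O-benzylcupreine or 9-O-benzylcupreidine (10 mol%, whichever delivers 21), 19 (3 equiv), CH2Cl2, −40 °C
Reagents that add atoms: none
Why: Proposed new method: the quinuclidine nitrogen of the catalyst should remove the acidic C3–H of 18 (its conjugated tautomer gives the same species) to form the aromatic 2-oxidofuran 20 as a hydrogen-bonded ion pair, while the 6'-OH group binds the carbonyl of acrolein, so that C3 adds to the β-carbon and the resulting enolate is protonated to the aldehyde. The closest known reaction type is the enantioselective Michael addition of α-substituted cyclic β-keto esters, azlactones and 3-substituted benzofuran-2(3H)-ones to acrolein and enones under bifunctional cinchona-base catalysis, which has not been shown for a 3-alkoxy-5-aryl-furan-2(3H)-one donor. No ring is closed in this step. The quaternary centre is set under catalyst control: the racemic C–H centre is erased in planar 20, the chiral ion pair is anchored through hydrogen bonds to the lactone carbonyl and the 3-alkoxy oxygen and exposes one face, and the pseudo-enantiomer of the catalyst is chosen so that the (R) centre forms. The step needs attack through C3 instead of C5, which is secured by the twisted ortho-substituted aryl group that shields C5, by the aryl–enol ester conjugation that survives only when C3 reacts, and by the catalyst holding acrolein next to C3. The weak base and low temperature should keep the allyloxy-substituted anion from a [2,3]-Wittig shift, and the enol lactone cannot lose the alkoxide by retro-oxa-Michael or retro-aldol cleavage.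

Step 13
Reactants: 21 3-[(3R)-5-Ar-2-oxo-3-(RO)-2,3-dihydrofuran-3-yl]propanal
Product: 22 (3R)-5-Ar-3-(but-3-en-1-yl)-3-(RO)furan-2(3H)-one
Conditions: Ph3PCH3Br, KN(SiMe3)2, THF, −78 °C to 0 °C
Reagents that add atoms: methyltriphenylphosphonium bromide, C[P+](c1ccccc1)(c1ccccc1)c1ccccc1.[Br-]
Why: Wittig methylenation in which the non-stabilised ylide should react with the aldehyde at −78 °C much faster than with the lactone carbonyl, and the quaternary centre carries no hydrogen and so cannot epimerise.

Step 14
Reactants: 22 (3R)-5-Ar-3-(but-3-en-1-yl)-3-(RO)furan-2(3H)-one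
Product: 23 (5R)-3-Ar-8-[(3E)-5-{[tert-butyl(dimethyl)silyl]oxy}-4-methylpent-3-en-1-yl]-2,6-dioxaspiro[4.6]undeca-3,8-dien-1-one
Conditions: second-generation Grubbs catalyst RuCl2(=CHPh)(H2IMes)(PCy3) (5 mol%), 1,4-benzoquinone (10 mol%), CH2Cl2 (5 mM), 40 °C
Reagents that add atoms: none
Why: Ring-closing metathesis in which the ruthenium carbene should load on the monosubstituted butenyl alkene and close onto the 1,1-disubstituted allyl ether alkene with loss of ethene, the only productive closure being the seven-membered one, which is helped by the quaternary spiro centre, while the trisubstituted side-chain alkene and the enol ester alkene are too hindered to compete and the ring alkene geometry is fixed by the ring.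

Step 15
Reactants: 23 (5R)-3-Ar-8-[(3E)-5-{[tert-butyl(dimethyl)silyl]oxy}-4-methylpent-3-en-1-yl]-2,6-dioxaspiro[4.6]undeca-3,8-dien-1-one
Product: 25 (2R)-2-[2-(2,5-dihydroxyphenyl)-2-oxoethyl]-6-[(3E)-5-hydroxy-4-methylpent-3-en-1-yl]-2,3,4,7-tetrahydrooxepine-2-carboxylic acid (CNP0570804.1), via protected keto acid 24 (not isolated)
Conditions: LiOH, THF/H2O, 0 °C; then aq. HCl (to about 2 M), THF/H2O, 40 °C, argon
Reagents that add atoms: lithium hydroxide, [Li+].[OH-]
Why: Acyl substitution at the enol lactone, an activated ester, by hydroxide at 0 °C should release the aryl ketone and the carboxylate while the phenols are still protected, and the aqueous acid that follows hydrolyses the two MOM acetals and the silyl ether without touching the stereocentre, which bears no hydrogen.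

Compound list
1 | 2',5'-dihydroxyacetophenone | CC(=O)c1cc(O)ccc1O | starting material
2 | 1-[2,5-bis(methoxymethoxy)phenyl]ethan-1-one | CC(=O)c1cc(OCOC)ccc1OCOC | intermediate
3 | ethyl glyoxylate | O=CC(=O)OCC | starting material
4 | lithium enolate of 2 | [Li]OC(=C)c1cc(OCOC)ccc1OCOC | intermediate
5 | ethyl 4-[2,5-bis(methoxymethoxy)phenyl]-2-hydroxy-4-oxobutanoate (racemic) | CCOC(=O)C(O)CC(=O)c1cc(OCOC)ccc1OCOC | intermediate
6 | ethyl 4-[2,5-bis(methoxymethoxy)phenyl]-2-(methanesulfonyloxy)-4-oxobutanoate (racemic) | CCOC(=O)C(OS(C)(=O)=O)CC(=O)c1cc(OCOC)ccc1OCOC | intermediate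
7 | ethyl (2E)-4-[2,5-bis(methoxymethoxy)phenyl]-4-oxobut-2-enoate | CCOC(=O)/C=C/C(=O)c1cc(OCOC)ccc1OCOC | intermediate
8 | 2-methylprop-2-en-1-ol | C=C(C)CO | starting material
9 | prenyl bromide (1-bromo-3-methylbut-2-ene) | CC(C)=CCBr | starting material
10 | dilithio dianion of 8 (lithium alkoxide and allyllithium) | [Li]CC(=C)CO[Li] | intermediate
11 | 6-methyl-2-methylidenehept-5-en-1-ol | OCC(=C)CCC=C(C)C | intermediate
12 | 6-methyl-2-methylidenehept-5-en-1-yl acetate | CC(=O)OCC(=C)CCC=C(C)C | intermediate
13 | (5E)-7-hydroxy-6-methyl-2-methylidenehept-5-en-1-yl acetate | CC(=O)OCC(=C)CC/C=C(\C)CO | intermediate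
14 | (5E)-7-{[tert-butyl(dimethyl)silyl]oxy}-6-methyl-2-methylidenehept-5-en-1-yl acetate | CC(=O)OCC(=C)CC/C=C(\C)CO[Si](C)(C)C(C)(C)C | intermediate
15 | (5E)-7-{[tert-butyl(dimethyl)silyl]oxy}-6-methyl-2-methylidenehept-5-en-1-ol | OCC(=C)CC/C=C(\C)CO[Si](C)(C)C(C)(C)C | intermediate
16 | ethyl 4-[2,5-bis(methoxymethoxy)phenyl]-4-oxo-2-(RO)butanoate (racemic) | CCOC(=O)C(CC(=O)c1cc(OCOC)ccc1OCOC)OCC(=C)CC/C=C(\C)CO[Si](C)(C)C(C)(C)C | intermediate
17 | 4-[2,5-bis(methoxymethoxy)phenyl]-4-oxo-2-(RO)butanoic acid (racemic) | OC(=O)C(CC(=O)c1cc(OCOC)ccc1OCOC)OCC(=C)CC/C=C(\C)CO[Si](C)(C)C(C)(C)C | intermediate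
18 | 5-[2,5-bis(methoxymethoxy)phenyl]-3-(RO)furan-2(3H)-one (racemic) | O=C1OC(c2cc(OCOC)ccc2OCOC)=CC1OCC(=C)CC/C=C(\C)CO[Si](C)(C)C(C)(C)C | intermediate
19 | acrolein | C=CC=O | starting material
20 | 2-oxidofuran anion of 18, ion-paired with the protonated catalyst | [O-]c1oc(-c2cc(OCOC)ccc2OCOC)cc1OCC(=C)CC/C=C(\C)CO[Si](C)(C)C(C)(C)C | intermediate
21 | 3-[(3R)-5-[2,5-bis(methoxymethoxy)phenyl]-2-oxo-3-(RO)-2,3-dihydrofuran-3-yl]propanal | O=CCC[C@@]1(C(=O)OC(c2cc(OCOC)ccc2OCOC)=C1)OCC(=C)CC/C=C(\C)CO[Si](C)(C)C(C)(C)C | intermediate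
22 | (3R)-5-[2,5-bis(methoxymethoxy)phenyl]-3-(but-3-en-1-yl)-3-(RO)furan-2(3H)-one | C=CCC[C@@]1(C(=O)OC(c2cc(OCOC)ccc2OCOC)=C1)OCC(=C)CC/C=C(\C)CO[Si](C)(C)C(C)(C)C | intermediate
23 | (5R)-3-[2,5-bis(methoxymethoxy)phenyl]-8-[(3E)-5-{[tert-butyl(dimethyl)silyl]oxy}-4-methylpent-3-en-1-yl]-2,6-dioxaspiro[4.6]undeca-3,8-dien-1-one | C/C(=C\CCC1=CCC[C@@]2(C(=O)OC(c3cc(OCOC)ccc3OCOC)=C2)OC1)CO[Si](C)(C)C(C)(C)C | intermediate
24 | (2R)-2-{2-[2,5-bis(methoxymethoxy)phenyl]-2-oxoethyl}-6-[(3E)-5-{[tert-butyl(dimethyl)silyl]oxy}-4-methylpent-3-en-1-yl]-2,3,4,7-tetrahydrooxepine-2-carboxylic acid (lithium carboxylate in the flask) | C/C(=C\CCC1=CCC[C@@](CC(=O)c2cc(OCOC)ccc2OCOC)(C(=O)O)OC1)CO[Si](C)(C)C(C)(C)C | intermediate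
25 | (2R)-2-[2-(2,5-dihydroxyphenyl)-2-oxoethyl]-6-[(3E)-5-hydroxy-4-methylpent-3-en-1-yl]-2,3,4,7-tetrahydrooxepine-2-carboxylic acid (CNP0570804.1) | C/C(=C\CCC1=CCC[C@@](CC(=O)c2cc(O)ccc2O)(C(=O)O)OC1)CO | target

Total step count: 15.
Longest linear sequence: 12 steps (steps 4 to 15, from 8 and 9 to 25). The aryl fragment 7 takes 3 steps and joins in step 9.

Steps most likely to fail

1. Step 12 (proposed new method). The furanolate may react through C5, the vinylogous position that deconjugated butenolides usually use under bifunctional base catalysis. The facial selectivity may also be low on this untested donor, or the allyloxy-substituted anion may undergo a [2,3]-Wittig shift. The fallback uses only known reaction types, sets out from ketone 2 and alcohol 15 and comes back at diene 22. Ketone 2 would be turned into trimethylsilyl enol ether F1 (TMSOTf, Et3N, CH2Cl2, 0 °C). F1 would be added to ethyl 2-oxohex-5-enoate F2 (from diethyl oxalate and but-3-enylmagnesium bromide, THF, −78 °C) in an enantioselective Mukaiyama aldol reaction catalysed by the divalent copper complex Cu(OTf)2/t-Bu-box (10 mol%, THF, −78 °C). The α-keto ester chelates the metal, and the ligand enantiomer is chosen so that the silylated (R)-adduct F3 forms, which mild acid work-up converts into tertiary alcohol F4. Me3SnOH would cleave the ethyl ester to hydroxy acid F5 and EDC·HCl would close 3-hydroxy enol lactone F6, in which retro-aldol cleavage is no longer possible. Alcohol 15 would be converted into allylic mesylate F7 (MsCl, Et3N, CH2Cl2, −20 °C). The sodium alkoxide of F6 (NaH, DMF, −20 °C) would be alkylated with F7 in a Williamson etherification to give 22, from which steps 14 and 15 follow unchanged.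

2. Step 9. The addition is reversible, the intermediate ketone enolate may add to a second molecule of 7 (oligomerisation), and the alkoxide may exchange the ethyl ester. The fallback sets out from hydroxy ester 5 (the product of step 2) and alcohol 15 and comes back at 16. Alcohol 15 would be converted into allylic bromide F8 (CBr4, PPh3, CH2Cl2, 0 °C). The secondary hydroxyl group of 5 would then be alkylated with F8 in the presence of Ag2O (Et2O, 4 Å molecular sieves, rt, dark). This silver-assisted etherification forms the C–O bond by substitution without generating an enolate, so neither elimination to 7 nor retro-aldol cleavage should intervene.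

3. Step 14. The ruthenium carbene formed on the butenyl group may dimerise by cross-metathesis, or be lost on the enol ester alkene, instead of closing onto the hindered 1,1-disubstituted alkene within the spiro framework. The fallback sets out from 22 and comes back at 24, and it opens the temporary furanone before the oxepine is closed. Methanolysis of the enol lactone (K2CO3 cat., MeOH, 0 °C) would give acyclic methyl keto ester F9, which has no enol ester alkene and no spiro strain. Ring-closing metathesis of F9 with the same catalyst should give oxepine methyl ester F10. Me3SnOH would cleave the methyl ester to keto acid 24, which is taken through the acid stage of step 15 to 25.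

Further compounds
F1 | step 12 | {1-[2,5-bis(methoxymethoxy)phenyl]ethenyl}oxy(trimethyl)silane | C=C(O[Si](C)(C)C)c1cc(OCOC)ccc1OCOC
F2 | step 12 | ethyl 2-oxohex-5-enoate | C=CCCC(=O)C(=O)OCC
F3 | step 12 | ethyl (2R)-4-[2,5-bis(methoxymethoxy)phenyl]-2-(but-3-en-1-yl)-4-oxo-2-[(trimethylsilyl)oxy]butanoate | C=CCC[C@@](CC(=O)c1cc(OCOC)ccc1OCOC)(C(=O)OCC)O[Si](C)(C)C
F4 | step 12 | ethyl (2R)-4-[2,5-bis(methoxymethoxy)phenyl]-2-(but-3-en-1-yl)-2-hydroxy-4-oxobutanoate | C=CCC[C@@](CC(=O)c1cc(OCOC)ccc1OCOC)(C(=O)OCC)O
F5 | step 12 | (2R)-4-[2,5-bis(methoxymethoxy)phenyl]-2-(but-3-en-1-yl)-2-hydroxy-4-oxobutanoic acid | C=CCC[C@@](CC(=O)c1cc(OCOC)ccc1OCOC)(C(=O)O)O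
F6 | step 12 | (3R)-5-[2,5-bis(methoxymethoxy)phenyl]-3-(but-3-en-1-yl)-3-hydroxyfuran-2(3H)-one | C=CCC[C@@]1(C(=O)OC(c2cc(OCOC)ccc2OCOC)=C1)O
F7 | step 12 | (5E)-7-{[tert-butyl(dimethyl)silyl]oxy}-6-methyl-2-methylidenehept-5-en-1-yl methanesulfonate | CS(=O)(=O)OCC(=C)CC/C=C(\C)CO[Si](C)(C)C(C)(C)C
F8 | step 9 | {[(2E)-6-(bromomethyl)-2-methylhepta-2,6-dien-1-yl]oxy}(tert-butyl)dimethylsilane | BrCC(=C)CC/C=C(\C)CO[Si](C)(C)C(C)(C)C
F9 | step 14 | methyl (2R)-4-[2,5-bis(methoxymethoxy)phenyl]-2-(but-3-en-1-yl)-4-oxo-2-(RO)butanoate | C=CCC[C@@](CC(=O)c1cc(OCOC)ccc1OCOC)(C(=O)OC)OCC(=C)CC/C=C(\C)CO[Si](C)(C)C(C)(C)C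
F10 | step 14 | methyl (2R)-2-{2-[2,5-bis(methoxymethoxy)phenyl]-2-oxoethyl}-6-[(3E)-5-{[tert-butyl(dimethyl)silyl]oxy}-4-methylpent-3-en-1-yl]-2,3,4,7-tetrahydrooxepine-2-carboxylate | C/C(=C\CCC1=CCC[C@@](CC(=O)c2cc(OCOC)ccc2OCOC)(C(=O)OC)OC1)CO[Si](C)(C)C(C)(C)C
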